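We choose to take the reagent charge as written and let it keep the books for this flask, supposing that starting material takes up reagent once to give a singly reacted form and again to give double product, one reagent per step.

| flask | starting material | reagent | remark | time |
|---|---|---|---|---|
| Saturday's | 0.50 mM | 0.75 equiv (in portions, 3) | run made earlier; portions every 3.0 s |  |
| Friday's | 0.50 mM | 1.1 equiv (in portions, 3) | run made earlier; portions every 3.0 s |  |
| flask | 0.50 mM | 1.50 equiv (in portions, 3) | the portions of reagent follow each other after 3.0 s, the first at the start | 50 min |

| run | time / min | starting material / % | mono adduct / % |
|---|---|---|---|
| Saturday's | 2.00 | 53.7 | 20.6 |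
| Saturday's | 6.00 | 49.2 | 20.0 |
| Saturday's | 10.0 | 50.0 | 20.1 |
| Saturday's | 15.0 | 50.5 | 20.4 |
| Saturday's | 25.0 | 50.6 | 21.0 |
| Saturday's | 30.0 | 50.0 | 20.0 |
| Friday's | 5.00 | 33.2 | 19.0 |
| Friday's | 10.0 | 33.0 | 17.0 |
| Friday's | 15.0 | 33.5 | 17.7 |
| Friday's | 20.0 | 32.9 | 17.5 |
| Friday's | 25.0 | 33.3 | 17.5 |
| Friday's | 30.0 | 34.0 | 16.8 |

(readings scatter by 0.5 percentage points)

- the reaction counts as stopped when no species that holds the starting material changes by six tenths of a point or more over the second half of the time

1. the state of affairs at 50 min: stopped, and by what, or still going (it is still moving / forward and back rates have come level / the reagent has run out first / all of the starting material has reacted)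
2. share of the starting material used up at 50 min
3. mono adduct at 50 min, in percent of the starting material charged
4. double product at 50 min, in percent of the starting material charged

Both runs stand flat after their first reading, with starting material near 50.1% on Saturday and 33.3% on Friday, and mono adduct near 20.3% and 17.3%. Our first estimate is that the reagent charged was used up. But if all that reacted and is not mono adduct is double product, the reagent taken is twice the conversion less the mono adduct: 79.5% of the starting material on Saturday against 75.0% charged, and 116% on Friday against 110%. A stronger reagent could close that gap, and so could an unseen singly reacted form. We do not separate the two from these readings, so we hold to the charge and accept that risk.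

The singly reacted pool is then twice the conversion minus the equivalents: 24.9% on Saturday. That alone gives no conversion, so we integrate. Both steps consume the same reagent, which cancels when one rate is divided by the other, and with a selectivity factor κ, the rate constant of the second step over that of the first, the pool is the remaining fraction s minus s to the power κ, over κ less one. Saturday's remaining half and pool of a quarter read as κ near 2, so the pool becomes remaining times used fraction, and for a flask with that κ which stops with its reagent used the books reduce to a rule: conversion times one-plus-conversion equals the equivalents.

We read that factor on Saturday, so we test it on Friday: the rule gives 66.2% against 66.7% read, a gap like the scatter of one reading. For the flask, assuming it too stops with its reagent used, we reckon conversion 82.3%, a singly reacted pool of 14.6%, and double product, the equivalents minus the conversion, 67.7%. Friday's seen share of the pool, 74.2%, puts mono adduct at 10.8%.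

The forecast says the reagent has run out first, with conversion 83.5%, mono adduct 9.5% and double product 74%, holding that "the reagent is about 5% stronger than stated".

The flask gives: the reagent has run out first, conversion 83.1%, mono adduct 10.5%, double product 66.9%.

    reagent + mono adduct → double product + by-product (k = 96.0 M⁻¹ s⁻¹)
    starting material + reagent → other mono adduct + by-product (k = 4.62 M⁻¹ s⁻¹)
    reagent + other mono adduct → double product + by-product (k = 18.1 M⁻¹ s⁻¹)
    starting material + reagent → mono adduct + by-product (k = 37.4 M⁻¹ s⁻¹)

Other mono adduct stands at 5.72% beside mono adduct 10.5% at 50.0 min, with reagent at 0%. Together they make 16.2% against our pool of 14.6%, and the equivalents minus the computed conversion give 66.9% of double product.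

On the neighbour flask charged with 0.900 equiv, the rule gives conversion 57.2%, pool 24.5% and double product 32.8%. That flask computes to conversion 57.4%, singly reacted forms 24.8% and double product 32.6%.

The readings are simulated for substances that don't exist, noise included.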